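**Retrosynthetic overview**
1. The target is a cis-fused (5β-H, 10β-CH3) bicyclic triterpene diol. The last step only removes the silyl group from O3.
2. The key disconnection is C14–C15. A C18 tricyclic enol ether, a C11 homogeranyl copper reagent and CH3I are joined in one flask by 1,2-metallate rearrangement with ring opening.
3. The enabling feature is that the oxygen of the C8 tertiary carbinol reaches C14 through C8–C9–C11–C12–C13. O8 and C14 can therefore be tied into a seven-membered 2,3,4,5-tetrahydrooxepine (ring C) fused to ring B at C8–C9. This ring forces O8 cis to C12 on C13=C14, makes C14–H lithiable and turns O8 into the internal leaving group.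
4. Rings A and B come fused in 6-methoxy-2-tetralone, whose anisole ring becomes ring B. C3 is set by ketone reduction, C5 by a catalytic proton shuttle after Birch reduction, C10 and C9 by cuprate addition and allylation, and C8 by methyl addition. Ring C is closed last by metathesis and opened again in the key step.
5. Homogeranyl iodide is made by the same type of rearrangement, in its known form, from 2,3-dihydrofuran.

Key step: step 12

Remark on the structure: read as written, the SMILES places H-5 and the C10 methyl on the same face (cis-fused decalin, 3S,5S,8R,9R,10S). The route is built for exactly this isomer, so trans-fused chiral-pool decalins are not used.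
Numbering: C1–C10 form the decalin (C3 secondary carbinol, C4 CMe2, C5/C10 ring fusion, C8 tertiary carbinol, C9 chain-bearing carbon). C11–C22 run outward from C9. β is the face of the C10 methyl. Ring A is C1–C5 plus C10, ring B is C5–C10, and ring C is O8–C8–C9–C11–C12–C13–C14. The cis-decalin is expected to rest in the chair–chair form with C4 equatorial and C1 axial on ring B.

**Step 1**
Reactants: 1 6-methoxy-2-tetralone
Product: 2 6-methoxy-1,1-dimethyl-2-tetralone
Conditions: MeI (2.2 equiv), KOtBu (2.2 equiv), THF–t-BuOH, 0 °C → rt
Reagents that add atoms: methyl iodide, CI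
Why: Double enolate C-alkylation at the doubly activated (benzylic and α-keto) methylene, the future C4, installs the gem-dimethyl group without creating a stereocentre.

**Step 2**
Reactants: 2 6-methoxy-1,1-dimethyl-2-tetralone
Product: 3 (S)-6-methoxy-1,1-dimethyl-1,2,3,4-tetrahydronaphthalen-2-ol
Conditions: (R)-Me-CBS oxazaborolidine (10 mol %), BH3·SMe2, THF, −20 °C; MeOH quench
Reagents that add atoms: none
Why: In this Corey–Bakshi–Shibata reduction the quaternary C4 is the large flank and C2H2 the small flank of the ketone, so the (R)-catalyst should deliver hydride to the face that gives the (3S)-carbinol.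

**Step 3**
Reactants: 3 (S)-6-methoxy-1,1-dimethyl-1,2,3,4-tetrahydronaphthalen-2-ol
Product: 4 (S)-2-(tert-butyldimethylsilyloxy)-6-methoxy-1,1-dimethyltetralin
Conditions: TBSOTf, 2,6-lutidine, CH2Cl2, 0 °C
Reagents that add atoms: tert-butyldimethylsilyl triflate, CC(C)(C)[Si](C)(C)OS(=O)(=O)C(F)(F)F
Why: Silylation with the reactive triflate covers the hindered neopentylic carbinol with a group that should survive dissolving metal, organometallic reagents and t-BuLi, and C3 is not touched.

**Step 4**
Reactants: 4 (S)-2-(tert-butyldimethylsilyloxy)-6-methoxy-1,1-dimethyltetralin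
Product: 6 (S)-6-(tert-butyldimethylsilyloxy)-5,5-dimethyl-3,4,5,6,7,8-hexahydronaphthalen-2(1H)-one (C8 ketone with C5=C10 double bond), via dihydroanisole 5 (not isolated)
Conditions: Li, NH3(l), THF, t-BuOH, −78 → −33 °C; NH4Cl; then (CO2H)2, THF–MeOH–H2O, rt
Reagents that add atoms: water, O
Why: Birch reduction of the anisole ring gives the 1,4-diene 5 (enol ether C7=C8, tetrasubstituted C5=C10), and mild enol ether hydrolysis releases the C8 ketone without conjugation while the silyl ether and C3 stay intact.

**Step 5**
Reactants: 6 β,γ-unsaturated ketone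
Product: 7 (4aS,6S)-6-(tert-butyldimethylsilyloxy)-5,5-dimethyl-4,4a,5,6,7,8-hexahydronaphthalen-2(3H)-one (C8 ketone, C9=C10, H-5 β and cis to the 3β-silyloxy group)
Conditions: 9-amino-9-deoxy-epi-cinchona diamine catalyst (10 mol %), ArCO2H co-catalyst (10 mol %), toluene, 0 °C
Reagents that add atoms: none
Why: This is the organocatalytic iminium/base (proton-shuttle) isomerisation of a Birch-derived cyclohex-3-enone to the cyclohex-2-enone, in which the catalyst takes one C9 proton and returns it suprafacially to C5, so the choice between the two pseudoenantiomeric catalysts should set H-5 on the β face, and any leakage appears as a separable C5 diastereomer because 6 is a single enantiomer.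

**Step 6**
Reactants: 7 conjugated enone
Product: 9 (3S,5S,9R,10S)-9β-allyl-3β-(tert-butyldimethylsilyloxy)-4,4,10β-trimethyl-cis-decal-8-one, via lithium C8–C9 enolate 8 (not isolated)
Conditions: Me2CuLi (from MeLi, CuI), Et2O, −20 → 0 °C; then allyl bromide, THF–HMPA, 0 °C → rt
Reagents that add atoms: lithium dimethylcuprate, [Li+].C[Cu-]C; allyl bromide, C=CCBr
Why: Gilman conjugate addition to the octalone takes place anti to the bulky C4 substituent on C5 and so puts the C10 methyl cis to H-5, and the regiodefined enolate 8 is then allylated axially on the convex β face, anti to the pseudoaxial C10–C1 bond, which sets C9 under kinetic control.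

**Step 7**
Reactants: 9 allyl ketone
Product: 10 (3S,5S,8R,9R,10S)-9β-allyl-3β-(tert-butyldimethylsilyloxy)-4,4,8β,10β-tetramethyl-cis-decalin-8α-ol
Conditions: MeLi, CeCl3 (anhydrous), THF, −78 °C; aq NH4Cl
Reagents that add atoms: methyllithium, C[Li]
Why: In this 1,2-addition of the weakly basic organocerium reagent, which avoids enolisation and C9 epimerisation, the axial α trajectory is blocked by the syn-axial C1 methylene, so methyl should enter equatorially and leave the oxygen axial (8β-CH3, 8α-OH).

**Step 8**
Reactants: 10 tertiary alcohol
Product: 11 8α-allyl ether of 10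
Conditions: KH, 18-crown-6 (cat.), allyl bromide, THF, 0 → 50 °C
Reagents that add atoms: allyl bromide, C=CCBr
Why: Williamson etherification of the naked potassium alkoxide with an activated halide forms the O8–C14 bond, and no stereocentre is involved.

**Step 9**
Reactants: 11 bis-allyl compound
Product: 13 tricyclic enol ether (ring C = 2,3,4,5-tetrahydrooxepine with C13=C14), via tricyclic allylic ether 12 (not isolated)
Conditions: second-generation Grubbs catalyst RuCl2(=CHPh)(PCy3)(H2IMes) (5 mol %), toluene (0.001 M), 80 °C, argon sparge; then RuHCl(CO)(PPh3)3 (5 mol %), 100 °C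
Reagents that add atoms: none
Why: Ring-closing metathesis of the two terminal allyl groups closes the seven-membered ring C (C12=C13, necessarily Z) with loss of ethylene, and the ruthenium hydride then moves the double bond one position into conjugation with O8 (allyl ether to enol ether isomerisation, the thermodynamic sink) without touching a stereocentre.

**Step 10**
Reactants: 14 2,3-dihydrofuran; 15 5-bromo-2-methylpent-2-ene
Product: 20 (E)-homogeraniol ((3E)-4,8-dimethylnona-3,7-dien-1-ol), via 5-lithio-2,3-dihydrofuran 16 (not isolated), via 4-methylpent-3-enyllithium 17 (not isolated), via mixed lithium cuprate 18 (not isolated), via ring-opened alkenylcopper alkoxide 19 (not isolated)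
Conditions: 14, t-BuLi, THF–pentane, −78 → 0 °C; 15, Li metal, Et2O, −10 °C; CuBr·SMe2, Et2O–SMe2, −40 °C, then both organolithiums, −40 °C → rt; MeI, 0 °C → rt; aq NH4Cl
Reagents that add atoms: methyl iodide, CI
Why: In this known 1,2-metallate rearrangement of the cuprate from 5-lithio-2,3-dihydrofuran, the 4-methylpent-3-enyl group migrates from copper to the oxygen-bearing vinyl carbon with inversion and ring opening, and methylation of the alkenylcopper with retention fixes the E-trisubstituted C17=C18 double bond.

**Step 11**
Reactants: 20 (E)-homogeraniol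
Product: 21 (E)-homogeranyl iodide ((3E)-1-iodo-4,8-dimethylnona-3,7-diene)
Conditions: I2, PPh3, imidazole, CH2Cl2, 0 °C
Reagents that add atoms: iodine, II
Why: Appel-type iodination of the primary homoallylic alcohol proceeds by SN2 displacement of the oxyphosphonium ion and leaves both double bonds untouched.

**Step 12**
Reactants: 13 tricyclic enol ether; 21 (E)-homogeranyl iodide
Product: 26 3-O-TBS ether of the target, via 14-lithio enol ether 22 (not isolated), via homogeranyllithium 23 (not isolated), via mixed lithium cuprate 24 (not isolated), via ring-opened alkenylcopper alkoxide 25 (not isolated)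
Conditions: 13, t-BuLi, THF, −78 → 0 °C; 21, t-BuLi (2 equiv), Et2O–pentane, −78 °C; CuBr·SMe2, −40 °C, then both organolithiums, −40 °C → rt; MeI, 0 °C → rt; aq NH4Cl–NH3
Reagents that add atoms: methyl iodide, CI
Why: Proposed new method: vinylic deprotonation of 13 at C14 gives 22, which combines with 23 and CuBr·SMe2 to the mixed ate complex 24; in 24 the homogeranyl carbon C15 migrates from monovalent copper to C14 in the plane of the double bond, anti to the C14–O8 bond, expelling the C8 alkoxide and forming C14–C15 while copper swings into the site vacated by oxygen (25), and methyl iodide then replaces copper with retention. The closest known reaction type is the 1,2-metallate rearrangement of cuprates made from 5-lithio-2,3-dihydrofuran or 6-lithio-3,4-dihydro-2H-pyran followed by alkylation (used as such in step 10); new here are the seven-membered ring and a tertiary alkoxide as leaving group. No ring is closed: ring C is opened, and the strain it stores (it holds O8 and C11 gauche, whereas they are trans-diaxial in the relaxed cis-decalin) should compensate for the poorer nucleofuge. No sp3 stereocentre is formed and C3, C5, C8, C9 and C10 are untouched; the one stereo-element created, the C13=C14 geometry, follows from the ring-enforced cis relation of O8 and C12, inversion at C14 in the migration and retention in the methylation, which together place C15 trans and the new methyl cis to C12 (E). The step needs C14–H rather than allylic C12–H lithiation (secured by the oxygen-assisted α-vinyl metalation typical of cyclic enol ethers), transfer of homogeranyl only (it is the sole sp3 ligand on copper), and C- rather than O-methylation (the alkenylcopper is far more reactive than the hindered tertiary lithium alkoxide). In one flask it joins the C18 and C11 halves, adds the C14 methyl carbon, fixes the trisubstituted E-olefin and unmasks the C8 hydroxyl.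

**Step 13**
Reactants: 26 3-O-TBS ether of the target
Product: 27 target IN0670, (3S,5S,8R,9R,10S)-diol
Conditions: TBAF, THF, 50 °C
Reagents that add atoms: none
Why: Fluoride-induced desilylation under non-acidic conditions frees the 3β-hydroxyl without risk to the tertiary alcohol or of cationic cyclisation of the triene.

**Compound list**
1 | 6-methoxy-2-tetralone | COc1ccc2c(c1)CCC(=O)C2 | starting material
2 | 6-methoxy-1,1-dimethyl-2-tetralone | COc1ccc2c(c1)CCC(=O)C2(C)C | intermediate
3 | (S)-6-methoxy-1,1-dimethyl-1,2,3,4-tetrahydronaphthalen-2-ol | COc1ccc2c(c1)CC[C@H](O)C2(C)C | intermediate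
4 | TBS ether of 3 | COc1ccc2c(c1)CC[C@H](O[Si](C)(C)C(C)(C)C)C2(C)C | intermediate
5 | dihydroanisole (C7=C8 enol ether, C5=C10) | COC1=CCC2=C(C1)CC[C@H](O[Si](C)(C)C(C)(C)C)C2(C)C | intermediate
6 | β,γ-unsaturated C8 ketone (C5=C10) | O=C1CCC2=C(C1)CC[C@H](O[Si](C)(C)C(C)(C)C)C2(C)C | intermediate
7 | conjugated enone (C9=C10), 3β-OTBS, 5β-H | O=C1C=C2CC[C@H](O[Si](C)(C)C(C)(C)C)C(C)(C)[C@H]2CC1 | intermediate
8 | lithium C8–C9 enolate of the 10β-methyl cis-decalone | [Li]OC1=C[C@@]2(C)CC[C@H](O[Si](C)(C)C(C)(C)C)C(C)(C)[C@H]2CC1 | intermediate
9 | 9β-allyl-3β-OTBS-4,4,10β-trimethyl-cis-decal-8-one | C=CC[C@@H]1[C@@]2(C)CC[C@H](O[Si](C)(C)C(C)(C)C)C(C)(C)[C@H]2CCC1=O | intermediate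
10 | 9β-allyl-3β-OTBS-4,4,8β,10β-tetramethyl-cis-decalin-8α-ol | C=CC[C@@H]1[C@@]2(C)CC[C@H](O[Si](C)(C)C(C)(C)C)C(C)(C)[C@H]2CC[C@@]1(C)O | intermediate
11 | 8α-allyl ether of 10 | C=CC[C@@H]1[C@@]2(C)CC[C@H](O[Si](C)(C)C(C)(C)C)C(C)(C)[C@H]2CC[C@@]1(C)OCC=C | intermediate
12 | tricyclic allylic ether (ring C with C12=C13) | C3=CC[C@@H]1[C@@]2(C)CC[C@H](O[Si](C)(C)C(C)(C)C)C(C)(C)[C@H]2CC[C@@]1(C)OC3 | intermediate
13 | tricyclic enol ether (ring C with C13=C14) | C3C[C@@H]1[C@@]2(C)CC[C@H](O[Si](C)(C)C(C)(C)C)C(C)(C)[C@H]2CC[C@@]1(C)OC=C3 | intermediate
14 | 2,3-dihydrofuran | C1CC=CO1 | starting material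
15 | 5-bromo-2-methylpent-2-ene | CC(C)=CCCBr | starting material
16 | 5-lithio-2,3-dihydrofuran | [Li]C1=CCCO1 | intermediate
17 | 4-methylpent-3-enyllithium | CC(C)=CCC[Li] | intermediate
18 | lithium (4,5-dihydrofuran-2-yl)(4-methylpent-3-enyl)cuprate | [Li+].CC(C)=CCC[Cu-]C1=CCCO1 | intermediate
19 | ring-opened alkenylcopper lithium alkoxide | CC(C)=CCC/C([Cu])=C/CCO[Li] | intermediate
20 | (E)-homogeraniol | CC(C)=CCC/C(C)=C/CCO | intermediate
21 | (E)-homogeranyl iodide | CC(C)=CCC/C(C)=C/CCI | intermediate
22 | 14-lithio derivative of 13 | C3C[C@@H]1[C@@]2(C)CC[C@H](O[Si](C)(C)C(C)(C)C)C(C)(C)[C@H]2CC[C@@]1(C)OC([Li])=C3 | intermediate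
23 | (E)-homogeranyllithium | CC(C)=CCC/C(C)=C/CC[Li] | intermediate
24 | mixed lithium cuprate (C14 and C15 both on copper) | [Li+].C3C[C@@H]1[C@@]2(C)CC[C@H](O[Si](C)(C)C(C)(C)C)C(C)(C)[C@H]2CC[C@@]1(C)OC([Cu-]CC/C=C(\C)CCC=C(C)C)=C3 | intermediate
25 | ring-opened C14 alkenylcopper, C8 lithium alkoxide | CC(C)=CCC/C(C)=C/CC/C([Cu])=C/CC[C@@H]1[C@@]2(C)CC[C@H](O[Si](C)(C)C(C)(C)C)C(C)(C)[C@H]2CC[C@@]1(C)O[Li] | intermediate
26 | 3-O-TBS ether of the target | CC(C)=CCC/C(C)=C/CC/C(C)=C/CC[C@@H]1[C@@]2(C)CC[C@H](O[Si](C)(C)C(C)(C)C)C(C)(C)[C@H]2CC[C@@]1(C)O | intermediate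
27 | IN0670 | CC(C)=CCC/C(C)=C/CC/C(C)=C/CC[C@@H]1[C@@]2(C)CC[C@H](O)C(C)(C)[C@H]2CC[C@@]1(C)O | target

**Totals**
Total step count: 13. Longest linear sequence: 11 steps (steps 1–9, 12, 13).

**Steps most likely to fail**

1. **Step 12** (bears the label). The migration may stall because a tertiary alkoxide is a reluctant leaving group. The cuprate would then simply be protonated on work-up, or allylic metalation and thermal decay of the cuprate would take over.
   - The fallback uses known chemistry, sets out from 13 (with 21) and comes back at 26.
   - 13 is lithiated as before and the vinyllithium is alkylated directly with iodide 21 in THF–DMPU. This forms the same C14–C15 bond and gives the 14-homogeranyl tricyclic enol ether F1.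
   - F1 is then submitted to the nickel-catalysed cross-coupling of enol ethers with Grignard reagents (MeMgBr, NiCl2(PPh3)2, toluene, reflux; zerovalent nickel inserts into the C14–O8 bond). This replaces O8 by methyl with retention, opens ring C and delivers 26 after aqueous work-up.

2. **Step 9.** Ring closure has to pay for turning ring B out of its resting form, so that O8 and C11 become gauche. Intermolecular metathesis (oligomerisation) may therefore outrun cyclisation, and the hydride may move the double bond away from oxygen.
   - The fallback sets out from 10 and comes back at 13. It has no bimolecular competitor in the ring-forming event.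
   - The allyl group of 10 is hydroborated (9-BBN, then H2O2–NaOH) to the primary alcohol F2.
   - F2 is oxidised (TEMPO, PhI(OAc)2) to the aldehyde F3.
   - F3 is homologated with the Ohira–Bestmann reagent (K2CO3, MeOH) to the terminal alkynol F4.
   - F4 undergoes tungsten-catalysed endo-selective alkynol cycloisomerisation (W(CO)6, Et3N, THF, hν). O8 adds to the terminal carbon of the derived vinylidene and gives 13 directly.

3. **Step 5.** The facial selectivity of the proton return may be poor if the catalyst and the resident C3 centre are mismatched. Slow re-entry of the product into the dienamine may erode what selectivity there is.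
   - The fallback sets out from 6 and comes back at 7. It replaces catalyst control by equilibration with recycling.
   - Aqueous HCl in THF conjugates 6 under thermodynamic control to 7 together with its C5 epimer F5.
   - The two are diastereomers and are separated by chromatography. F5 is resubmitted to the same acid, which re-equilibrates it through the common dienol, so the material is funnelled into 7 over several passes.

**Further compounds**
F1 | step 12 | 14-homogeranyl tricyclic enol ether | C3C[C@@H]1[C@@]2(C)CC[C@H](O[Si](C)(C)C(C)(C)C)C(C)(C)[C@H]2CC[C@@]1(C)OC(CC/C=C(\C)CCC=C(C)C)=C3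
F2 | step 9 | 9β-(3-hydroxypropyl) analogue of 10 | OCCC[C@@H]1[C@@]2(C)CC[C@H](O[Si](C)(C)C(C)(C)C)C(C)(C)[C@H]2CC[C@@]1(C)O
F3 | step 9 | 9β-(3-oxopropyl) analogue of 10 | O=CCC[C@@H]1[C@@]2(C)CC[C@H](O[Si](C)(C)C(C)(C)C)C(C)(C)[C@H]2CC[C@@]1(C)O
F4 | step 9 | 9β-(but-3-ynyl) analogue of 10 | C#CCC[C@@H]1[C@@]2(C)CC[C@H](O[Si](C)(C)C(C)(C)C)C(C)(C)[C@H]2CC[C@@]1(C)O
F5 | step 5 | C5 epimer of 7 (5α-H) | O=C1C=C2CC[C@H](O[Si](C)(C)C(C)(C)C)C(C)(C)[C@@H]2CC1
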